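**Strategy.** Everything rests on opening the carbocycle (C4a–C5–C6–C7–C8–C8a) between C7 and C8. Ring atoms C7 and C8 form an α-ketol: C8 is a ketone and C7 a tertiary alcohol bearing CH3. This acyloin is made by umpolung, the C8 carbonyl carbon acting as nucleophile toward a C7 methyl ketone. One carbene-catalysed aldehyde–ketone benzoin step forms C7–C8, closes the six-membered ring and sets C7. Its precursor is an acyclic keto-aldehyde from (R)-malic acid: C7 methyl ketone, C6 silyl ether, C4a dioxolane, C8 aldehyde. The orsellinate, C1 and the epoxyalkynyl arm follow on the ring; a gold-catalysed 6-endo closure then builds the pyran.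

Key step: step 8

Remark: atoms carry the 1H-isochromene numbering of the target (C1, O2, C3, C4, C4a, C5–C8, C8a) throughout.
Remark: the target is (6R,7R) with C6–O and C7–OH cis and a trans epoxide, (2S,3R) on the oxirane; (R)-malic acid carries its C2 into C6 with the same descriptor, and the epoxide requires the D-(−)-tartrate in the Sharpless step.
Remark: C1 is attached before the epoxyalkyne, because a 2-(oxymethyl)-1,3-dione loses formaldehyde too easily and zerovalent palladium must not meet the propargylic epoxide in a later hot coupling; the orsellinate is attached early, so that the last step is a mild desilylation.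
Assumption: one enantiomer of the aminoindanol-derived triazolium salt is taken as matched with the (5R) substrate (attack on the Si face of the C7 ketone); the pairing is to be established on the first run of step 8.

**Route**

Step 1
Reactants: 1 (R)-malic acid
Product: 2 (R)-2-(2,2-dimethyl-5-oxo-1,3-dioxolan-4-yl)acetic acid
Conditions: 2,2-dimethoxypropane, p-TsOH·H2O (cat.), CH2Cl2, 23 °C
Reagents that add atoms: 2,2-dimethoxypropane, COC(C)(C)OC
Why: Acid-catalysed acetalisation ties the α-hydroxy acid into a five-membered 1,3-dioxolan-4-one, which tells the two carboxyl groups apart without touching the stereocentre (future C6).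

Step 2
Reactants: 2 (R)-2-(2,2-dimethyl-5-oxo-1,3-dioxolan-4-yl)acetic acid; 3 allyltributylstannane
Product: 5 (5R)-2,2-dimethyl-5-(2-oxopent-4-en-1-yl)-1,3-dioxolan-4-one, via acid chloride 4 (not isolated)
Conditions: (COCl)2, DMF (cat.), CH2Cl2, 0 °C to 23 °C; concentrate; then 3, PdCl2(PPh3)2 (2 mol %), THF, 50 °C
Reagents that add atoms: oxalyl chloride, ClC(=O)C(=O)Cl (chlorine of 4)
Why: Acid chloride formation and a Stille-type acyl coupling (acyl–palladium, allyl transfer from tin) give the β,γ-unsaturated ketone under neutral conditions that spare the dioxolanone, which an allyl Grignard reagent would attack.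

Step 3
Reactants: 5 (5R)-2,2-dimethyl-5-(2-oxopent-4-en-1-yl)-1,3-dioxolan-4-one
Product: 6 (5R)-2,2-dimethyl-5-{[2-(prop-2-en-1-yl)-1,3-dioxolan-2-yl]methyl}-1,3-dioxolan-4-one
Conditions: TMSOCH2CH2OTMS, TMSOTf (5 mol %), CH2Cl2, −78 to −20 °C; pyridine quench
Reagents that add atoms: 1,2-bis(trimethylsilyloxy)ethane, C[Si](C)(C)OCCO[Si](C)(C)C
Why: Noyori ketalisation at low temperature masks the C4a ketone without moving the β,γ-double bond into conjugation and without β-elimination of the C6 oxygen.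

Step 4
Reactants: 6 (5R)-2,2-dimethyl-5-{[2-(prop-2-en-1-yl)-1,3-dioxolan-2-yl]methyl}-1,3-dioxolan-4-one
Product: 7 (2R)-2-hydroxy-N-methoxy-N-methyl-3-[2-(prop-2-en-1-yl)-1,3-dioxolan-2-yl]propanamide
Conditions: MeNHOMe·HCl, i-PrMgCl, THF, −20 °C; then 6, −20 to 0 °C; aq. NH4Cl
Reagents that add atoms: N,O-dimethylhydroxylamine hydrochloride, CNOC.Cl
Why: The chloromagnesium amide opens the activated lactone carbonyl (Weinreb amide formation from an ester) and releases acetone and the C6 hydroxyl, with C6 untouched because no bond to it is broken.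

Step 5
Reactants: 7 (2R)-2-hydroxy-N-methoxy-N-methyl-3-[2-(prop-2-en-1-yl)-1,3-dioxolan-2-yl]propanamide
Product: 8 (2R)-2-[(tert-butyldimethylsilyl)oxy]-N-methoxy-N-methyl-3-[2-(prop-2-en-1-yl)-1,3-dioxolan-2-yl]propanamide
Conditions: TBSCl, imidazole, DMF, 23 °C
Reagents that add atoms: tert-butyldimethylsilyl chloride, C[Si](C)(Cl)C(C)(C)C
Why: Routine silylation of a secondary alcohol gives a base-stable, non-chelating ether that also prevents lactol formation with the later aldehyde.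

Step 6
Reactants: 8 (2R)-2-[(tert-butyldimethylsilyl)oxy]-N-methoxy-N-methyl-3-[2-(prop-2-en-1-yl)-1,3-dioxolan-2-yl]propanamide
Product: 9 (3R)-3-[(tert-butyldimethylsilyl)oxy]-4-[2-(prop-2-en-1-yl)-1,3-dioxolan-2-yl]butan-2-one
Conditions: MeMgBr, THF, −78 to 0 °C; aq. NH4Cl
Reagents that add atoms: methylmagnesium bromide, C[Mg]Br
Why: Weinreb ketone synthesis, in which the magnesium chelate stops the addition at the methyl ketone; ketal and alkene are inert and C6 is not epimerised at low temperature.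

Step 7
Reactants: 9 (3R)-3-[(tert-butyldimethylsilyl)oxy]-4-[2-(prop-2-en-1-yl)-1,3-dioxolan-2-yl]butan-2-one
Product: 11 (5R)-5-[(tert-butyldimethylsilyl)oxy]-3,3-(ethylenedioxy)-6-oxoheptanal, via secondary ozonide 10 (not isolated)
Conditions: O3, CH2Cl2, −78 °C (Sudan red end point); PPh3, −78 to 23 °C
Reagents that add atoms: ozone, [O-][O+]=O
Why: Ozonolysis with reductive work-up cleaves only the terminal alkene and unveils the C8 aldehyde last, under neutral conditions, beside the C7 ketone.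

Step 8
Reactants: 11 (5R)-5-[(tert-butyldimethylsilyl)oxy]-3,3-(ethylenedioxy)-6-oxoheptanal
Product: 12 (2R,3R)-3-[(tert-butyldimethylsilyl)oxy]-5,5-(ethylenedioxy)-2-hydroxy-2-methylcyclohexan-1-one
Conditions: cis-2-(pentafluorophenyl)-5a,10b-dihydro-4H,6H-indeno[2,1-b][1,2,4]triazolo[4,3-d][1,4]oxazin-2-ium tetrafluoroborate (15 mol %, matched enantiomer), i-Pr2NEt (15 mol %), toluene (0.03 M), 23 °C
Reagents that add atoms: none
Why: Deprotonation of the triazolium salt gives a carbene that adds to the C8 formyl group; a proton shift turns the adduct into an enaminol with nucleophilic C8, this carbon bonds to the C7 carbonyl, and after proton transfer the carbene leaves and unveils the C8 ketone. The closest known reaction type is the triazolium-catalysed intramolecular crossed aldehyde–ketone benzoin that gives cyclic tertiary α-ketols. The carbocycle closes in a 6-exo-trig mode through a chair-like transition state. The new C7 centre is controlled by the C6 silyloxy group, which lies equatorial and anti to the forming C7–C8 bond (Felkin–Anh sense) while the methyl group takes the equatorial site, so Si-face attack should place C7–OH cis to C6–O (7R); the chiral triazolium is chosen to reinforce this bias. No chemoselectivity problem arises, because the enaminol can come only from the C8 aldehyde and the only carbonyl it can reach is the C7 ketone, C4a being held as a ketal. A catalytic amount of a weak amine base at room temperature guards against C6 epimerisation and against β-elimination of the ketal oxygen, which would in any case be reversible for the tethered dioxolane.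

Step 9
Reactants: 12 (2R,3R)-3-[(tert-butyldimethylsilyl)oxy]-5,5-(ethylenedioxy)-2-hydroxy-2-methylcyclohexan-1-one
Product: 13 (2R,3R)-5,5-(ethylenedioxy)-2,3-dihydroxy-2-methylcyclohexan-1-one
Conditions: TBAF, AcOH (1:1), THF, 0 to 23 °C
Reagents that add atoms: none
Why: Fluoride cleaves the Si–O bond, and the acetic acid buffer keeps the α-ketol and the β-keto ketal from base-induced retro-aldol or ring-opening elimination.

Step 10
Reactants: 14 orsellinic acid
Product: 15 tert-butyldimethylsilyl 2,4-bis[(tert-butyldimethylsilyl)oxy]-6-methylbenzoate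
Conditions: TBSCl (3.5 equiv), imidazole, DMAP (cat.), DMF, 40 °C
Reagents that add atoms: tert-butyldimethylsilyl chloride, C[Si](C)(Cl)C(C)(C)C
Why: Exhaustive silylation masks both phenols and the acid in one operation, the labile silyl ester serving as a latent acid chloride.

Step 11
Reactants: 15 tert-butyldimethylsilyl 2,4-bis[(tert-butyldimethylsilyl)oxy]-6-methylbenzoate
Product: 16 2,4-bis[(tert-butyldimethylsilyl)oxy]-6-methylbenzoyl chloride
Conditions: (COCl)2, DMF (cat.), CH2Cl2, 0 to 23 °C; concentrate, use crude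
Reagents that add atoms: oxalyl chloride, ClC(=O)C(=O)Cl
Why: Silyl esters are converted by the chloroiminium salt from oxalyl chloride and DMF into acid chlorides under neutral conditions, so the aryl silyl ethers survive.

Step 12
Reactants: 13 (2R,3R)-5,5-(ethylenedioxy)-2,3-dihydroxy-2-methylcyclohexan-1-one; 16 2,4-bis[(tert-butyldimethylsilyl)oxy]-6-methylbenzoyl chloride
Product: 17 (1R,2R)-5,5-(ethylenedioxy)-2-hydroxy-2-methyl-3-oxocyclohexyl 2,4-bis[(tert-butyldimethylsilyl)oxy]-6-methylbenzoate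
Conditions: DMAP (2 equiv), Et3N, CH2Cl2, 0 to 40 °C
Reagents that add atoms: none
Why: DMAP-mediated acylation should occur only at the secondary C6 hydroxyl, the tertiary C7 hydroxyl being far less reactive, and C6 keeps its configuration because its C–O bond is untouched.

Step 13
Reactants: 17 (1R,2R)-5,5-(ethylenedioxy)-2-hydroxy-2-methyl-3-oxocyclohexyl 2,4-bis[(tert-butyldimethylsilyl)oxy]-6-methylbenzoate
Product: 18 (1R,2R)-2-hydroxy-2-methyl-3,5-dioxocyclohexyl 2,4-bis[(tert-butyldimethylsilyl)oxy]-6-methylbenzoate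
Conditions: 1 M aq. HCl, THF, 23 °C
Reagents that add atoms: water, O
Why: Acid hydrolysis of the β-keto ketal is driven by formation of the enolised cyclic 1,3-dione, and aryl silyl ethers and the hindered benzoate tolerate dilute acid at room temperature.

Step 14
Reactants: 18 (1R,2R)-2-hydroxy-2-methyl-3,5-dioxocyclohexyl 2,4-bis[(tert-butyldimethylsilyl)oxy]-6-methylbenzoate
Product: 19 (1R,6R)-3,6-dihydroxy-4-iodo-6-methyl-5-oxocyclohex-3-en-1-yl 2,4-bis[(tert-butyldimethylsilyl)oxy]-6-methylbenzoate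
Conditions: NIS (1.05 equiv), CH2Cl2, 0 °C, dark
Reagents that add atoms: N-iodosuccinimide, O=C1CCC(=O)N1I
Why: Electrophilic α-halogenation of a 1,3-dicarbonyl compound: the dione enol is by far the most nucleophilic site and takes iodine at C8a, the handle for C1.

Step 15
Reactants: 19 (1R,6R)-3,6-dihydroxy-4-iodo-6-methyl-5-oxocyclohex-3-en-1-yl 2,4-bis[(tert-butyldimethylsilyl)oxy]-6-methylbenzoate
Product: 20 (1R,6R)-6-hydroxy-4-iodo-6-methyl-5-oxo-3-[(trifluoromethanesulfonyl)oxy]cyclohex-3-en-1-yl 2,4-bis[(tert-butyldimethylsilyl)oxy]-6-methylbenzoate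
Conditions: Tf2O (1.1 equiv), 2,6-lutidine, CH2Cl2, −78 °C
Reagents that add atoms: trifluoromethanesulfonic anhydride, O=S(=O)(OS(=O)(=O)C(F)(F)F)C(F)(F)F
Why: O-Triflation of the dione enolate should occur at the less hindered oxygen on C4a (next to C5H2) and not at the C8 oxygen beside quaternary C7, which keeps C8 as the ketone; hindered base and low temperature spare the tertiary alcohol.

Step 16
Reactants: 20 (1R,6R)-6-hydroxy-4-iodo-6-methyl-5-oxo-3-[(trifluoromethanesulfonyl)oxy]cyclohex-3-en-1-yl 2,4-bis[(tert-butyldimethylsilyl)oxy]-6-methylbenzoate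
Product: 21 (1R,6R)-6-hydroxy-4-(hydroxymethyl)-6-methyl-5-oxo-3-[(trifluoromethanesulfonyl)oxy]cyclohex-3-en-1-yl 2,4-bis[(tert-butyldimethylsilyl)oxy]-6-methylbenzoate
Conditions: Bu3SnCH2OH (1.1 equiv), Pd(PPh3)4 (10 mol %), 1,4-dioxane, 80 °C, dark
Reagents that add atoms: (tributylstannyl)methanol, OC[Sn](CCCC)(CCCC)CCCC
Why: Stille coupling in which, with Pd(PPh3)4 in a non-polar solvent and no halide additive, insertion into the carbon–iodine bond at C8a is faster than into the C4a triflate, and the stannane transfers the hydroxymethyl group (C1).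

Step 17
Reactants: 22 (E)-but-2-en-1-ol
Product: 23 [(2R,3R)-3-methyloxiran-2-yl]methanol
Conditions: Ti(OiPr)4 (10 mol %), D-(−)-diisopropyl tartrate (12 mol %), t-BuOOH, 4 Å MS, CH2Cl2, −20 °C
Reagents that add atoms: tert-butyl hydroperoxide, CC(C)(C)OO
Why: Sharpless asymmetric epoxidation, in which the titanium complex of the D-(−)-tartrate delivers oxygen to the face of the (E)-allylic alcohol that gives the (2R,3R)-epoxide and so sets both epoxide centres of the target.

Step 18
Reactants: 23 [(2R,3R)-3-methyloxiran-2-yl]methanol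
Product: 24 (2S,3R)-3-methyloxirane-2-carbaldehyde
Conditions: PhI(OAc)2, TEMPO (10 mol %), CH2Cl2, 0 to 23 °C; aq. NaHCO3 wash, kept as CH2Cl2 solution
Reagents that add atoms: none
Why: The oxoammonium-mediated oxidation stops at the aldehyde under near-neutral conditions that neither open nor epimerise the epoxide, and the volatile product is not isolated neat.

Step 19
Reactants: 24 (2S,3R)-3-methyloxirane-2-carbaldehyde
Product: 25 (2R,3R)-2-ethynyl-3-methyloxirane
Conditions: dimethyl (1-diazo-2-oxopropyl)phosphonate, K2CO3, MeOH, 0 to 23 °C; extracted and used as a titrated THF solution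
Reagents that add atoms: dimethyl (1-diazo-2-oxopropyl)phosphonate, CC(=O)C(=[N+]=[N-])P(=O)(OC)OC
Why: Seyferth–Gilbert homologation with the Ohira–Bestmann reagent turns the aldehyde into the terminal alkyne through a diazoalkene and a 1,2-hydrogen shift, and the carbonate conditions do not epimerise the oxirane carbon.

Step 20
Reactants: 21 (1R,6R)-6-hydroxy-4-(hydroxymethyl)-6-methyl-5-oxo-3-[(trifluoromethanesulfonyl)oxy]cyclohex-3-en-1-yl 2,4-bis[(tert-butyldimethylsilyl)oxy]-6-methylbenzoate; 25 (2R,3R)-2-ethynyl-3-methyloxirane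
Product: 26 (1R,6R)-6-hydroxy-4-(hydroxymethyl)-6-methyl-3-{[(2R,3R)-3-methyloxiran-2-yl]ethynyl}-5-oxocyclohex-3-en-1-yl 2,4-bis[(tert-butyldimethylsilyl)oxy]-6-methylbenzoate
Conditions: PdCl2(PPh3)2 (5 mol %), CuI (10 mol %), Et3N, THF, 0 to 23 °C
Reagents that add atoms: none
Why: Sonogashira coupling of the electron-poor vinylogous acyl triflate runs at or below room temperature, where fast oxidative addition keeps zerovalent palladium away from the propargylic epoxide, whose centres are carried in unchanged.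

Step 21
Reactants: 26 (1R,6R)-6-hydroxy-4-(hydroxymethyl)-6-methyl-3-{[(2R,3R)-3-methyloxiran-2-yl]ethynyl}-5-oxocyclohex-3-en-1-yl 2,4-bis[(tert-butyldimethylsilyl)oxy]-6-methylbenzoate
Product: 27 (6R,7R)-7-hydroxy-7-methyl-3-[(2S,3R)-3-methyloxiran-2-yl]-8-oxo-5,6,7,8-tetrahydro-1H-isochromen-6-yl 2,4-bis[(tert-butyldimethylsilyl)oxy]-6-methylbenzoate
Conditions: Ph3PAuNTf2 (3 mol %), CH2Cl2, 0 °C
Reagents that add atoms: none
Why: π-Acid-catalysed hydroalkoxylation in which the C1 hydroxyl attacks C3, the δ-terminus of the ynenone, in a 6-endo-dig closure that the polarisation of the conjugated system favours over 5-exo attack at C4, and protodeauration gives the 1H-isochromene.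

Step 22
Reactants: 27 (6R,7R)-7-hydroxy-7-methyl-3-[(2S,3R)-3-methyloxiran-2-yl]-8-oxo-5,6,7,8-tetrahydro-1H-isochromen-6-yl 2,4-bis[(tert-butyldimethylsilyl)oxy]-6-methylbenzoate
Product: 28 (6R,7R)-7-hydroxy-7-methyl-3-[(2S,3R)-3-methyloxiran-2-yl]-8-oxo-5,6,7,8-tetrahydro-1H-isochromen-6-yl 2,4-dihydroxy-6-methylbenzoate (CNP0323247.1)
Conditions: TBAF (2.2 equiv), AcOH (2.2 equiv), THF, 0 °C
Reagents that add atoms: none
Why: Buffered fluoride cleaves the two aryl silyl ethers quickly, and the epoxide, dienol ether, α-ketol and hindered ester should be stable to these near-neutral conditions.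

**Compound list**

1 | (R)-malic acid | O[C@H](CC(=O)O)C(=O)O | starting material
2 | (R)-2-(2,2-dimethyl-5-oxo-1,3-dioxolan-4-yl)acetic acid | OC(=O)C[C@H]1OC(C)(C)OC1=O | intermediate
3 | allyltributylstannane | C=CC[Sn](CCCC)(CCCC)CCCC | starting material
4 | (R)-(2,2-dimethyl-5-oxo-1,3-dioxolan-4-yl)acetyl chloride | ClC(=O)C[C@H]1OC(C)(C)OC1=O | intermediate
5 | (5R)-2,2-dimethyl-5-(2-oxopent-4-en-1-yl)-1,3-dioxolan-4-one | C=CCC(=O)C[C@H]1OC(C)(C)OC1=O | intermediate
6 | (5R)-2,2-dimethyl-5-{[2-(prop-2-en-1-yl)-1,3-dioxolan-2-yl]methyl}-1,3-dioxolan-4-one | C=CCC1(C[C@H]2OC(C)(C)OC2=O)OCCO1 | intermediate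
7 | (2R)-2-hydroxy-N-methoxy-N-methyl-3-[2-(prop-2-en-1-yl)-1,3-dioxolan-2-yl]propanamide | C=CCC1(C[C@@H](O)C(=O)N(C)OC)OCCO1 | intermediate
8 | (2R)-2-[(tert-butyldimethylsilyl)oxy]-N-methoxy-N-methyl-3-[2-(prop-2-en-1-yl)-1,3-dioxolan-2-yl]propanamide | C=CCC1(C[C@@H](O[Si](C)(C)C(C)(C)C)C(=O)N(C)OC)OCCO1 | intermediate
9 | (3R)-3-[(tert-butyldimethylsilyl)oxy]-4-[2-(prop-2-en-1-yl)-1,3-dioxolan-2-yl]butan-2-one | C=CCC1(C[C@@H](O[Si](C)(C)C(C)(C)C)C(C)=O)OCCO1 | intermediate
10 | secondary ozonide of 9 (1,2,4-trioxolane in place of the alkene) | CC(=O)[C@H](O[Si](C)(C)C(C)(C)C)CC1(CC2OCOO2)OCCO1 | intermediate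
11 | (5R)-5-[(tert-butyldimethylsilyl)oxy]-3,3-(ethylenedioxy)-6-oxoheptanal | CC(=O)[C@H](O[Si](C)(C)C(C)(C)C)CC1(CC=O)OCCO1 | intermediate
12 | (2R,3R)-3-[(tert-butyldimethylsilyl)oxy]-5,5-(ethylenedioxy)-2-hydroxy-2-methylcyclohexan-1-one | CC(C)(C)[Si](C)(C)O[C@@H]1CC2(OCCO2)CC(=O)[C@]1(C)O | intermediate
13 | (2R,3R)-5,5-(ethylenedioxy)-2,3-dihydroxy-2-methylcyclohexan-1-one | O[C@@H]1CC2(OCCO2)CC(=O)[C@]1(C)O | intermediate
14 | orsellinic acid | Cc1cc(O)cc(O)c1C(=O)O | starting material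
15 | tert-butyldimethylsilyl 2,4-bis[(tert-butyldimethylsilyl)oxy]-6-methylbenzoate | Cc1cc(O[Si](C)(C)C(C)(C)C)cc(O[Si](C)(C)C(C)(C)C)c1C(=O)O[Si](C)(C)C(C)(C)C | intermediate
16 | 2,4-bis[(tert-butyldimethylsilyl)oxy]-6-methylbenzoyl chloride | Cc1cc(O[Si](C)(C)C(C)(C)C)cc(O[Si](C)(C)C(C)(C)C)c1C(Cl)=O | intermediate
17 | (1R,2R)-5,5-(ethylenedioxy)-2-hydroxy-2-methyl-3-oxocyclohexyl 2,4-bis[(tert-butyldimethylsilyl)oxy]-6-methylbenzoate | Cc1cc(O[Si](C)(C)C(C)(C)C)cc(O[Si](C)(C)C(C)(C)C)c1C(=O)O[C@@H]1CC2(OCCO2)CC(=O)[C@]1(C)O | intermediate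
18 | (1R,2R)-2-hydroxy-2-methyl-3,5-dioxocyclohexyl 2,4-bis[(tert-butyldimethylsilyl)oxy]-6-methylbenzoate (drawn as the diketone) | Cc1cc(O[Si](C)(C)C(C)(C)C)cc(O[Si](C)(C)C(C)(C)C)c1C(=O)O[C@@H]1CC(=O)CC(=O)[C@]1(C)O | intermediate
19 | (1R,6R)-3,6-dihydroxy-4-iodo-6-methyl-5-oxocyclohex-3-en-1-yl 2,4-bis[(tert-butyldimethylsilyl)oxy]-6-methylbenzoate (enol form of the 2-iodo-1,3-dione, iodine on C8a) | Cc1cc(O[Si](C)(C)C(C)(C)C)cc(O[Si](C)(C)C(C)(C)C)c1C(=O)O[C@@H]1CC(O)=C(I)C(=O)[C@]1(C)O | intermediate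
20 | (1R,6R)-6-hydroxy-4-iodo-6-methyl-5-oxo-3-[(trifluoromethanesulfonyl)oxy]cyclohex-3-en-1-yl 2,4-bis[(tert-butyldimethylsilyl)oxy]-6-methylbenzoate | Cc1cc(O[Si](C)(C)C(C)(C)C)cc(O[Si](C)(C)C(C)(C)C)c1C(=O)O[C@@H]1CC(OS(=O)(=O)C(F)(F)F)=C(I)C(=O)[C@]1(C)O | intermediate
21 | (1R,6R)-6-hydroxy-4-(hydroxymethyl)-6-methyl-5-oxo-3-[(trifluoromethanesulfonyl)oxy]cyclohex-3-en-1-yl 2,4-bis[(tert-butyldimethylsilyl)oxy]-6-methylbenzoate | Cc1cc(O[Si](C)(C)C(C)(C)C)cc(O[Si](C)(C)C(C)(C)C)c1C(=O)O[C@@H]1CC(OS(=O)(=O)C(F)(F)F)=C(CO)C(=O)[C@]1(C)O | intermediate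
22 | (E)-but-2-en-1-ol (crotyl alcohol) | C/C=C/CO | starting material
23 | [(2R,3R)-3-methyloxiran-2-yl]methanol | OC[C@H]1O[C@@H]1C | intermediate
24 | (2S,3R)-3-methyloxirane-2-carbaldehyde | O=C[C@H]1O[C@@H]1C | intermediate
25 | (2R,3R)-2-ethynyl-3-methyloxirane | C#C[C@H]1O[C@@H]1C | intermediate
26 | (1R,6R)-6-hydroxy-4-(hydroxymethyl)-6-methyl-3-{[(2R,3R)-3-methyloxiran-2-yl]ethynyl}-5-oxocyclohex-3-en-1-yl 2,4-bis[(tert-butyldimethylsilyl)oxy]-6-methylbenzoate | Cc1cc(O[Si](C)(C)C(C)(C)C)cc(O[Si](C)(C)C(C)(C)C)c1C(=O)O[C@@H]1CC(C#C[C@H]2O[C@@H]2C)=C(CO)C(=O)[C@]1(C)O | intermediate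
27 | (6R,7R)-7-hydroxy-7-methyl-3-[(2S,3R)-3-methyloxiran-2-yl]-8-oxo-5,6,7,8-tetrahydro-1H-isochromen-6-yl 2,4-bis[(tert-butyldimethylsilyl)oxy]-6-methylbenzoate | Cc1cc(O[Si](C)(C)C(C)(C)C)cc(O[Si](C)(C)C(C)(C)C)c1C(=O)O[C@@H]1CC2=C(COC([C@H]3O[C@@H]3C)=C2)C(=O)[C@]1(C)O | intermediate
28 | (6R,7R)-7-hydroxy-7-methyl-3-[(2S,3R)-3-methyloxiran-2-yl]-8-oxo-5,6,7,8-tetrahydro-1H-isochromen-6-yl 2,4-dihydroxy-6-methylbenzoate (CNP0323247.1) | Cc1cc(O)cc(O)c1C(=O)O[C@@H]1CC2=C(COC([C@H]3O[C@@H]3C)=C2)C(=O)[C@]1(C)O | target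

**Step count and risks**

Total step count: 22. Longest linear sequence: 17 steps (steps 1–9, 12–16 and 20–22); steps 10–11 and 17–19 are the two side branches.

The three steps most likely to fail:

1. Step 8. The ring closure may give the wrong face at the C7 ketone (trans ketol), or the aldehyde may be lost through β-elimination of the ketal oxygen and aldol reactions under the basic carbene conditions. The fallback sets out from 9 and returns at 12, and fixes C7 by a hydroxyl-directed epoxidation. Petasis methylenation (Cp2TiMe2, toluene, 65 °C) of the ketone gives tert-butyldimethyl({(3R)-2-methyl-4-[2-(prop-2-en-1-yl)-1,3-dioxolan-2-yl]but-1-en-3-yl}oxy)silane F1. Ring-closing metathesis with the second-generation Grubbs catalyst joins the isopropenyl carbon (C7) to the inner allyl carbon (C8) and gives (9R)-9-[(tert-butyldimethylsilyl)oxy]-8-methyl-1,4-dioxaspiro[4.5]dec-7-ene F2. TBAF frees the allylic alcohol (9R)-8-methyl-1,4-dioxaspiro[4.5]dec-7-en-9-ol F3. Epoxidation with VO(acac)2 and t-BuOOH delivers oxygen syn to the C6 hydroxyl, which fixes the C7–O bond cis to C6–O, and gives (7S,8R,9R)-7,8-epoxy-8-methyl-1,4-dioxaspiro[4.5]decan-9-ol F4. Silylation (TBSCl, imidazole) gives the epoxy silyl ether (7S,8S,9R)-9-[(tert-butyldimethylsilyl)oxy]-7,8-epoxy-8-methyl-1,4-dioxaspiro[4.5]decane F5. Hydroxide (aq. KOH, DMSO) opens the epoxide at the secondary C8 with inversion to (7R,8S,9R)-9-[(tert-butyldimethylsilyl)oxy]-8-methyl-1,4-dioxaspiro[4.5]decane-7,8-diol F6. Dess–Martin oxidation of the secondary C8 alcohol then gives 12.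

2. Step 16. Insertion of palladium into the C4a triflate may compete, or transfer of the sp3 hydroxymethyl group may be too slow, so that the iodo triflate decomposes at 80 °C. The fallback sets out from 20 and returns at 21, and brings in C1 as a vinyl group that transfers at room temperature. Stille coupling with tributyl(vinyl)stannane (Pd(PPh3)4, CuI, THF, 23 °C) gives (1R,6R)-4-ethenyl-6-hydroxy-6-methyl-5-oxo-3-[(trifluoromethanesulfonyl)oxy]cyclohex-3-en-1-yl 2,4-bis[(tert-butyldimethylsilyl)oxy]-6-methylbenzoate F7. Lemieux–Johnson cleavage of the terminal alkene (OsO4 cat., NaIO4, 2,6-lutidine, dioxane–water) gives (1R,6R)-4-formyl-6-hydroxy-6-methyl-5-oxo-3-[(trifluoromethanesulfonyl)oxy]cyclohex-3-en-1-yl 2,4-bis[(tert-butyldimethylsilyl)oxy]-6-methylbenzoate F8. NaBH(OAc)3 reduces the aldehyde but not the hindered conjugated ketone and gives 21.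

3. Step 12. Acylation of the C6 hydroxyl, which sits next to the quaternary C7, by the doubly ortho-substituted acid chloride may be too slow, with loss of the acid chloride or silyl migration. The fallback sets out from 7 (with 16) and returns at 17; the ester is attached while the alcohol is unhindered and is carried through the ring closure. Acylation of 7 with 16 (DMAP, Et3N) gives (2R)-1-[methoxy(methyl)amino]-1-oxo-3-[2-(prop-2-en-1-yl)-1,3-dioxolan-2-yl]propan-2-yl 2,4-bis[(tert-butyldimethylsilyl)oxy]-6-methylbenzoate F9. MeMgBr at −78 °C, to which the hindered benzoate should be inert, gives (2R)-3-oxo-1-[2-(prop-2-en-1-yl)-1,3-dioxolan-2-yl]butan-2-yl 2,4-bis[(tert-butyldimethylsilyl)oxy]-6-methylbenzoate F10. Ozonolysis with PPh3 work-up gives (2R)-3-oxo-1-[2-(2-oxoethyl)-1,3-dioxolan-2-yl]butan-2-yl 2,4-bis[(tert-butyldimethylsilyl)oxy]-6-methylbenzoate F11. The carbene-catalysed benzoin of step 8 applied to this keto-aldehyde gives 17 directly, without the silyl ether and its removal.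

Further compounds
F1 | step 8 | tert-butyldimethyl({(3R)-2-methyl-4-[2-(prop-2-en-1-yl)-1,3-dioxolan-2-yl]but-1-en-3-yl}oxy)silane | C=CCC1(C[C@@H](O[Si](C)(C)C(C)(C)C)C(C)=C)OCCO1
F2 | step 8 | (9R)-9-[(tert-butyldimethylsilyl)oxy]-8-methyl-1,4-dioxaspiro[4.5]dec-7-ene | CC1=CCC2(OCCO2)C[C@H]1O[Si](C)(C)C(C)(C)C
F3 | step 8 | (9R)-8-methyl-1,4-dioxaspiro[4.5]dec-7-en-9-ol | CC1=CCC2(OCCO2)C[C@H]1O
F4 | step 8 | (7S,8R,9R)-7,8-epoxy-8-methyl-1,4-dioxaspiro[4.5]decan-9-ol (epoxide oxygen syn to the hydroxyl) | O[C@@H]1CC2(OCCO2)C[C@@H]3O[C@]13C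
F5 | step 8 | (7S,8S,9R)-9-[(tert-butyldimethylsilyl)oxy]-7,8-epoxy-8-methyl-1,4-dioxaspiro[4.5]decane | CC(C)(C)[Si](C)(C)O[C@@H]1CC2(OCCO2)C[C@@H]3O[C@]13C
F6 | step 8 | (7R,8S,9R)-9-[(tert-butyldimethylsilyl)oxy]-8-methyl-1,4-dioxaspiro[4.5]decane-7,8-diol | CC(C)(C)[Si](C)(C)O[C@@H]1CC2(OCCO2)C[C@@H](O)[C@]1(C)O
F7 | step 16 | (1R,6R)-4-ethenyl-6-hydroxy-6-methyl-5-oxo-3-[(trifluoromethanesulfonyl)oxy]cyclohex-3-en-1-yl 2,4-bis[(tert-butyldimethylsilyl)oxy]-6-methylbenzoate | Cc1cc(O[Si](C)(C)C(C)(C)C)cc(O[Si](C)(C)C(C)(C)C)c1C(=O)O[C@@H]1CC(OS(=O)(=O)C(F)(F)F)=C(C=C)C(=O)[C@]1(C)O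
F8 | step 16 | (1R,6R)-4-formyl-6-hydroxy-6-methyl-5-oxo-3-[(trifluoromethanesulfonyl)oxy]cyclohex-3-en-1-yl 2,4-bis[(tert-butyldimethylsilyl)oxy]-6-methylbenzoate | Cc1cc(O[Si](C)(C)C(C)(C)C)cc(O[Si](C)(C)C(C)(C)C)c1C(=O)O[C@@H]1CC(OS(=O)(=O)C(F)(F)F)=C(C=O)C(=O)[C@]1(C)O
F9 | step 12 | (2R)-1-[methoxy(methyl)amino]-1-oxo-3-[2-(prop-2-en-1-yl)-1,3-dioxolan-2-yl]propan-2-yl 2,4-bis[(tert-butyldimethylsilyl)oxy]-6-methylbenzoate | C=CCC1(C[C@@H](OC(=O)c2c(C)cc(O[Si](C)(C)C(C)(C)C)cc2O[Si](C)(C)C(C)(C)C)C(=O)N(C)OC)OCCO1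
F10 | step 12 | (2R)-3-oxo-1-[2-(prop-2-en-1-yl)-1,3-dioxolan-2-yl]butan-2-yl 2,4-bis[(tert-butyldimethylsilyl)oxy]-6-methylbenzoate | C=CCC1(C[C@@H](OC(=O)c2c(C)cc(O[Si](C)(C)C(C)(C)C)cc2O[Si](C)(C)C(C)(C)C)C(C)=O)OCCO1
F11 | step 12 | (2R)-3-oxo-1-[2-(2-oxoethyl)-1,3-dioxolan-2-yl]butan-2-yl 2,4-bis[(tert-butyldimethylsilyl)oxy]-6-methylbenzoate | CC(=O)[C@H](OC(=O)c1c(C)cc(O[Si](C)(C)C(C)(C)C)cc1O[Si](C)(C)C(C)(C)C)CC1(CC=O)OCCO1
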